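**Assumption:** 2-methoxyresorcinol (1), ethyl (S)-lactate (5) and all reagents are bought. In each half, C1′ is the benzylic carbon and C2′ the methyl-bearing carbon. Ring A carries one ring CH; ring B is fully substituted.

## Retrosynthetic overview

1. The target differs from a C2-symmetric diolide 16 only by one phenolic OH on ring B. That OH goes in last: one ring of 16 is oxidised to a hydroxy-p-quinone (dearomatised) and reduced back.
2. 16 is opened at both ester C–O bonds. Each is made by Mitsunobu SN2 at C2′ (inversion), first between two halves, then as the ring closure; a single hydroxy acid would only close to a six-membered lactone.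
3. Each half comes from carboxylate-directed ortho-lithiation of a protected 2,4-dihydroxy-3-methoxybenzoic acid and Felkin–Anh addition to (S)-lactaldehyde; this sets C1′ and differentiates the two side-chain oxygens.
4. The acid comes from symmetric 2-methoxyresorcinol by Kolbe–Schmitt carboxylation; the aldehyde comes from ethyl (S)-lactate.
5. Ring order: both benzene rings are bought; the only ring built is the 12-membered diolide (step 10); ring B is then re-oxidised (step 12).

## Route

Step 1
Reactants: 1 2-methoxyresorcinol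
Product: 2 2,4-dihydroxy-3-methoxybenzoic acid
Conditions: KHCO3 (3 equiv), CO2 (5 bar), H2O, 100 °C; then aq. HCl
Reagents that add atoms: carbon dioxide, O=C=O
Why: Kolbe–Schmitt carboxylation goes ortho/para to the hydroxyls, and because C4 and C6 of symmetric 1 are equivalent only one acid can form.

Step 2
Reactants: 2 2,4-dihydroxy-3-methoxybenzoic acid
Product: 4 3-methoxy-2,4-bis(triisopropylsilyloxy)benzoic acid, via silyl ester 3 (not isolated)
Conditions: TIPSOTf (3.3 equiv), 2,6-lutidine, CH2Cl2, 0 °C to rt; then AcOH–THF–H2O, rt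
Reagents that add atoms: triisopropylsilyl triflate, CC(C)[Si](C(C)C)(C(C)C)OS(=O)(=O)C(F)(F)F
Why: exhaustive O-silylation followed by selective hydrolysis of the labile silyl ester gives aryl TIPS ethers that tolerate organolithiums and do not direct metalation.

Step 3
Reactants: 5 ethyl (S)-lactate
Product: 6 ethyl (S)-2-(triethylsilyloxy)propanoate
Conditions: TESCl, imidazole, DMF, 0 °C to rt
Reagents that add atoms: chlorotriethylsilane, CC[Si](Cl)(CC)CC
Why: standard O-silylation of a secondary alcohol that does not touch the stereocentre.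

Step 4
Reactants: 6 ethyl (S)-2-(triethylsilyloxy)propanoate
Product: 7 (S)-2-(triethylsilyloxy)propanal
Conditions: i-Bu2AlH (1.05 equiv), CH2Cl2, −78 °C; aq. KNaC4H4O6
Reagents that add atoms: none
Why: partial ester reduction stops at the aluminium hemiacetal at −78 °C, and the α-silyloxy aldehyde is configurationally stable when used directly.

Step 5
Reactants: 4 3-methoxy-2,4-bis(triisopropylsilyloxy)benzoic acid; 7 (S)-2-(triethylsilyloxy)propanal
Product: 10 6-[(1R,2S)-1-(tert-butyldimethylsilyloxy)-2-(triethylsilyloxy)propyl]-3-methoxy-2,4-bis(triisopropylsilyloxy)benzoic acid, via dilithiated benzoate 8 (not isolated), via dilithium alkoxide 9 (not isolated)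
Conditions: s-BuLi (2.2 equiv), TMEDA, THF, −90 °C; 7, −90 to −78 °C; TBSOTf (1.1 equiv), −78 °C; AcOH
Reagents that add atoms: tert-butyldimethylsilyl triflate, CC(C)(C)[Si](C)(C)OS(=O)(=O)C(F)(F)F
Why: carboxylate-directed ortho-metalation lithiates the only position ortho to CO2Li, the aryllithium adds to 7 under Felkin–Anh control (silyloxy group anti to the incoming aryl) to give the anti (1′R,2′S) alkoxide (dr about 5:1 expected), and trapping it at −78 °C as the TBS ether prevents phthalide formation.

Step 6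
Reactants: 10 acid from step 5
Product: 11 phenacyl 6-[(1R,2S)-1-(tert-butyldimethylsilyloxy)-2-(triethylsilyloxy)propyl]-3-methoxy-2,4-bis(triisopropylsilyloxy)benzoate
Conditions: PhCOCH2Br, Et3N, DMF, rt
Reagents that add atoms: phenacyl bromide, O=C(CBr)c1ccccc1
Why: carboxylate O-alkylation (SN2 at the phenacyl carbon) is insensitive to the steric shielding of the di-ortho-substituted carboxyl.

Step 7
Reactants: 11 phenacyl ester
Product: 12 phenacyl 6-[(1R,2S)-1-(tert-butyldimethylsilyloxy)-2-hydroxypropyl]-3-methoxy-2,4-bis(triisopropylsilyloxy)benzoate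
Conditions: PPTS (cat.), MeOH–CH2Cl2, 0 °C
Reagents that add atoms: none
Why: acid-catalysed methanolysis cleaves the TES ether much faster than the hindered benzylic TBS ether or the aryl TIPS ethers.

Step 8
Reactants: 10 acid from step 5; 12 alcohol from step 7
Product: 13 linear dimer: phenacyl ester of unit B whose C2′ oxygen carries the acyl group of 10 (unit B 1′R,2′R; unit A 1′R,2′S with OTES)
Conditions: PPh3, DIAD, toluene, 0 °C to rt
Reagents that add atoms: none
Why: Mitsunobu esterification uses the hindered carboxylate as the nucleophile in an SN2 displacement at the activated carbinol, so the shielded carbonyl is never attacked and C2′ of unit B inverts from S to R.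

Step 9
Reactants: 13 linear dimer
Product: 14 seco acid: unit B benzoic acid free, unit A C2′ hydroxyl free (unit A 1′R,2′S; unit B 1′R,2′R)
Conditions: Zn dust, AcOH–THF–H2O (3:1:1), rt
Reagents that add atoms: none
Why: zinc reductively cleaves the phenacyl ester at its α-keto C–O bond while the aqueous acetic acid hydrolyses the TES ether, leaving the benzylic TBS and aryl TIPS ethers intact.

Step 10
Reactants: 14 seco acid
Product: 15 protected C2-symmetric 12-membered diolide (both benzylic oxygens as TBS ethers, four phenols as TIPS ethers, all four stereocentres R)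
Conditions: PPh3, DIAD, toluene, 0.002 M, slow addition of 14, rt
Reagents that add atoms: none
Why: Mitsunobu macrolactonization at high dilution can only join the single acid and the single hydroxyl, which sit in different halves, and the SN2 inversion sets the last C2′ as R.

Step 11
Reactants: 15 protected diolide
Product: 16 C2-symmetric diolide: head-to-tail bis-lactone of two 2,4-dihydroxy-3-methoxy-6-[(1R,2R)-1,2-dihydroxypropyl]benzoic acid units, each acid esterified by the C2′ hydroxyl of the other
Conditions: HF·pyridine (excess), pyridine, THF, 0 °C to rt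
Reagents that add atoms: none
Why: fluoride-driven Si–O cleavage under weakly acidic conditions frees all six hydroxyls without forming alkoxides, which would trigger translactonization to phthalides.

Step 12
Reactants: 16 C2-symmetric diolide
Product: 18 target diolide CNP0086623.2, via hydroxyquinone 17 (not isolated)
Conditions: (KSO3)2NO (2 equiv), KH2PO4 buffer pH 6, acetone–H2O, 0 °C to rt, stopped at about half conversion; then Na2S2O4, H2O–EtOAc, argon
Reagents that add atoms: potassium nitrosodisulfonate, [K+].[K+].[O]N(S(=O)(=O)[O-])S(=O)(=O)[O-]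
Why: Teuber oxidation dearomatises one ring at its only free CH (para to the 2-OH, ortho to the 4-OH), either ring of C2-symmetric 16 gives the same hydroxy-p-quinone, and dithionite reduction re-aromatises it to the 2,4,5-trihydroxy-3-methoxy ring B; mono-oxidation is statistical (about 40–45 % expected), with 16 recovered and recycled.

## Compound list

1 | 2-methoxyresorcinol | COc1c(O)cccc1O | starting material
2 | 2,4-dihydroxy-3-methoxybenzoic acid | COc1c(O)ccc(C(=O)O)c1O | intermediate
3 | triisopropylsilyl 3-methoxy-2,4-bis(triisopropylsilyloxy)benzoate | COc1c(O[Si](C(C)C)(C(C)C)C(C)C)ccc(C(=O)O[Si](C(C)C)(C(C)C)C(C)C)c1O[Si](C(C)C)(C(C)C)C(C)C | intermediate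
4 | 3-methoxy-2,4-bis(triisopropylsilyloxy)benzoic acid | COc1c(O[Si](C(C)C)(C(C)C)C(C)C)ccc(C(=O)O)c1O[Si](C(C)C)(C(C)C)C(C)C | intermediate
5 | ethyl (S)-lactate | C[C@H](O)C(=O)OCC | starting material
6 | ethyl (S)-2-(triethylsilyloxy)propanoate | C[C@H](O[Si](CC)(CC)CC)C(=O)OCC | intermediate
7 | (S)-2-(triethylsilyloxy)propanal | C[C@H](O[Si](CC)(CC)CC)C=O | intermediate
8 | lithium 6-lithio-3-methoxy-2,4-bis(triisopropylsilyloxy)benzoate | [Li+].[Li]c1cc(O[Si](C(C)C)(C(C)C)C(C)C)c(OC)c(O[Si](C(C)C)(C(C)C)C(C)C)c1C(=O)[O-] | intermediate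
9 | dilithium salt (benzylic alkoxide and carboxylate) of 6-[(1R,2S)-1-hydroxy-2-(triethylsilyloxy)propyl]-3-methoxy-2,4-bis(triisopropylsilyloxy)benzoic acid | [Li+].[Li+].C[C@H](O[Si](CC)(CC)CC)[C@H]([O-])c1cc(O[Si](C(C)C)(C(C)C)C(C)C)c(OC)c(O[Si](C(C)C)(C(C)C)C(C)C)c1C(=O)[O-] | intermediate
10 | 6-[(1R,2S)-1-(tert-butyldimethylsilyloxy)-2-(triethylsilyloxy)propyl]-3-methoxy-2,4-bis(triisopropylsilyloxy)benzoic acid | C[C@H](O[Si](CC)(CC)CC)[C@H](O[Si](C)(C)C(C)(C)C)c1cc(O[Si](C(C)C)(C(C)C)C(C)C)c(OC)c(O[Si](C(C)C)(C(C)C)C(C)C)c1C(=O)O | intermediate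
11 | phenacyl ester of 10 | C[C@H](O[Si](CC)(CC)CC)[C@H](O[Si](C)(C)C(C)(C)C)c1cc(O[Si](C(C)C)(C(C)C)C(C)C)c(OC)c(O[Si](C(C)C)(C(C)C)C(C)C)c1C(=O)OCC(=O)c1ccccc1 | intermediate
12 | phenacyl 6-[(1R,2S)-1-(tert-butyldimethylsilyloxy)-2-hydroxypropyl]-3-methoxy-2,4-bis(triisopropylsilyloxy)benzoate | C[C@H](O)[C@H](O[Si](C)(C)C(C)(C)C)c1cc(O[Si](C(C)C)(C(C)C)C(C)C)c(OC)c(O[Si](C(C)C)(C(C)C)C(C)C)c1C(=O)OCC(=O)c1ccccc1 | intermediate
13 | linear dimer: acyl group of 10 on the C2′ oxygen of the unit B phenacyl ester (unit A 1′R,2′S with OTES; unit B 1′R,2′R) | C[C@H](O[Si](CC)(CC)CC)[C@H](O[Si](C)(C)C(C)(C)C)c1cc(O[Si](C(C)C)(C(C)C)C(C)C)c(OC)c(O[Si](C(C)C)(C(C)C)C(C)C)c1C(=O)O[C@H](C)[C@H](O[Si](C)(C)C(C)(C)C)c1cc(O[Si](C(C)C)(C(C)C)C(C)C)c(OC)c(O[Si](C(C)C)(C(C)C)C(C)C)c1C(=O)OCC(=O)c1ccccc1 | intermediate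
14 | seco acid: 13 without the phenacyl and TES groups | C[C@H](O)[C@H](O[Si](C)(C)C(C)(C)C)c1cc(O[Si](C(C)C)(C(C)C)C(C)C)c(OC)c(O[Si](C(C)C)(C(C)C)C(C)C)c1C(=O)O[C@H](C)[C@H](O[Si](C)(C)C(C)(C)C)c1cc(O[Si](C(C)C)(C(C)C)C(C)C)c(OC)c(O[Si](C(C)C)(C(C)C)C(C)C)c1C(=O)O | intermediate
15 | protected C2-symmetric diolide (2 benzylic OTBS, 4 aryl OTIPS, all four stereocentres R) | COc1c(O[Si](C(C)C)(C(C)C)C(C)C)cc2c(c1O[Si](C(C)C)(C(C)C)C(C)C)C(=O)O[C@H](C)[C@H](O[Si](C)(C)C(C)(C)C)c1cc(O[Si](C(C)C)(C(C)C)C(C)C)c(OC)c(O[Si](C(C)C)(C(C)C)C(C)C)c1C(=O)O[C@H](C)[C@@H]2O[Si](C)(C)C(C)(C)C | intermediate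
16 | C2-symmetric diolide (both rings 2,4-dihydroxy-3-methoxy, all four stereocentres R) | COc1c(O)cc2c(c1O)C(=O)O[C@H](C)[C@H](O)c1cc(O)c(OC)c(O)c1C(=O)O[C@H](C)[C@@H]2O | intermediate
17 | mono-quinone: 16 with ring B as 4-hydroxy-3-methoxy-2,5-benzoquinone | COc1c(O)cc2c(c1O)C(=O)O[C@H](C)[C@H](O)C1=C(C(=O)O[C@H](C)[C@@H]2O)C(=O)C(OC)=C(O)C1=O | intermediate
18 | CNP0086623.2 | COc1c(O)cc2c(c1O)C(=O)O[C@H](C)[C@H](O)c1c(O)c(O)c(OC)c(O)c1C(=O)O[C@H](C)[C@@H]2O | target

## Step count and risks

Total: 12 steps. Longest linear sequence: 10 steps (1 → 2 → 4 → 10 → 11 → 12 → 13 → 14 → 15 → 16 → 18; the lactate branch 5 → 6 → 7 joins at step 5 and is equally long).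

**Step 5** is the most demanding step: regioselective lithiation, Felkin–Anh addition and silyl trapping must all work in one flask, and a TES shift to the benzylic alkoxide or premature lactonization would spoil it. The fallback sets out from 4 (with 7) and returns at 10. The same lithiation and addition are quenched with aqueous acid so that the adduct closes to the phthalide (3R)-6-methoxy-3-[(1S)-1-(triethylsilyloxy)ethyl]-5,7-bis(triisopropylsilyloxy)-2-benzofuran-1(3H)-one F1. The lactone protects the benzylic oxygen and the carboxyl together and lets the minor C1′ epimer be removed by crystallisation or chromatography. LiOH in THF–H2O at 0 °C opens it to the lithium hydroxy carboxylate F2. TBSCl and imidazole in DMF silylate both oxygens to the TBS ether TBS ester F3. Brief K2CO3 in MeOH–H2O cleaves only the silyl ester and gives 10.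

**Step 10** closes a 12-membered ring by SN2 at a β-branched secondary carbinol, so oligomers and elimination are the likely failures. Step 8 carries the same SN2 risk in milder form and would be cured the same way. The fallback sets out from 14 and returns at 15. The hydroxyl is first turned into an isolated leaving group: MsCl and Et3N in CH2Cl2 at −20 °C with NaHCO3 work-up give the mesylate acid F4. Its cesium carboxylate (Cs2CO3, DMF, 0.002 M, 50 °C) then closes the ring by intramolecular carboxylate alkylation with the same inversion, with no phosphonium chemistry involved.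

**Step 12** may fail because the ester-bearing ring is oxidised only sluggishly by the nitroxyl radical, and it is statistical in any case. The fallback sets out from 16 and returns at 18. Magnesium-phenoxide-directed ortho-formylation (MgCl2, Et3N, paraformaldehyde, THF, 60 °C, one equivalent) installs a formyl group at the only open ring position of one ring to give the mono-aldehyde F5. A Dakin oxidation (H2O2, catalytic (PhSe)2, CH2Cl2) converts it to the aryl formate F6. Dilute aqueous NaHCO3 hydrolyses the formate to 18. Mono-functionalisation remains statistical, but the oxygen is introduced by C-formylation and oxidative rearrangement rather than through a quinone.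

## Further compounds

F1 | step 5 | (3R)-6-methoxy-3-[(1S)-1-(triethylsilyloxy)ethyl]-5,7-bis(triisopropylsilyloxy)-2-benzofuran-1(3H)-one | C[C@H](O[Si](CC)(CC)CC)[C@@H]1OC(=O)c2c(O[Si](C(C)C)(C(C)C)C(C)C)c(OC)c(O[Si](C(C)C)(C(C)C)C(C)C)cc21
F2 | step 5 | lithium 6-[(1R,2S)-1-hydroxy-2-(triethylsilyloxy)propyl]-3-methoxy-2,4-bis(triisopropylsilyloxy)benzoate | [Li+].C[C@H](O[Si](CC)(CC)CC)[C@H](O)c1cc(O[Si](C(C)C)(C(C)C)C(C)C)c(OC)c(O[Si](C(C)C)(C(C)C)C(C)C)c1C(=O)[O-]
F3 | step 5 | tert-butyldimethylsilyl ester of 10 | C[C@H](O[Si](CC)(CC)CC)[C@H](O[Si](C)(C)C(C)(C)C)c1cc(O[Si](C(C)C)(C(C)C)C(C)C)c(OC)c(O[Si](C(C)C)(C(C)C)C(C)C)c1C(=O)O[Si](C)(C)C(C)(C)C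
F4 | step 10 | C2′ methanesulfonate of seco acid 14 (unit A 1′R,2′S) | C[C@H](OS(C)(=O)=O)[C@H](O[Si](C)(C)C(C)(C)C)c1cc(O[Si](C(C)C)(C(C)C)C(C)C)c(OC)c(O[Si](C(C)C)(C(C)C)C(C)C)c1C(=O)O[C@H](C)[C@H](O[Si](C)(C)C(C)(C)C)c1cc(O[Si](C(C)C)(C(C)C)C(C)C)c(OC)c(O[Si](C(C)C)(C(C)C)C(C)C)c1C(=O)O
F5 | step 12 | 16 with a formyl group on the free ring position of one ring | COc1c(O)cc2c(c1O)C(=O)O[C@H](C)[C@H](O)c1c(C=O)c(O)c(OC)c(O)c1C(=O)O[C@H](C)[C@@H]2O
F6 | step 12 | 16 with a formyloxy group on that ring position (formate ester of 18) | COc1c(O)cc2c(c1O)C(=O)O[C@H](C)[C@H](O)c1c(OC=O)c(O)c(OC)c(O)c1C(=O)O[C@H](C)[C@@H]2O
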